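Readings and results were generated by integration with made-up constants; noise was put on by code.

At early times E leaves the noon flask at 0.0900 /min of its charge while D appears at 0.00900 /min, ten times slower. The balance of E, the limiting reagent, therefore leaves 32.4% of the charge in neither form after 4.00 min. That is more than the 10.0% that X amounts to, which points to an unread store that forms first and feeds D afterwards.

| flask | E | Q | X | remark | time |
|---|---|---|---|---|---|
| noon | 0.10 M | 0.17 M | 10 mM | run made earlier |  |
| spring | 0.10 M | 0.76 M | 10 mM | run made earlier |  |
| dusk | 0.10 M | 2.4 M | 10 mM | run made earlier |  |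
| epsilon | 0.10 M | 0.200 M | 10 mM |  | 15 min |
| theta | 0.10 M | 0.400 M | 10 mM |  | 15 min |
| gamma | 0.10 M | 0.800 M | 10 mM |  | 15 min |
| alpha | 0.10 M | 1.50 M | 10 mM |  | 15 min |
| eta | 0.10 M | 3.00 M | 10 mM |  | 15 min |

| run | time / min | D / % | E / % |
|---|---|---|---|
| noon | 4.00 | 3.6 | 64.0 |
| noon | 8.00 | 9.7 | 54.9 |
| noon | 12.0 | 17.8 | 45.6 |
| noon | 15.0 | 21.9 | 43.6 |
| spring | 2.00 | 2.5 | 76.8 |
| spring | 5.00 | 11.8 | 57.1 |
| spring | 10.0 | 26.4 | 45.1 |
| spring | 15.0 | 42.5 | 36.4 |
| dusk | 4.00 | 9.3 | 62.3 |
| dusk | 8.00 | 25.8 | 48.3 |
| dusk | 12.0 | 38.4 | 38.9 |
| dusk | 15.0 | 48.5 | 32.3 |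

(standard deviation of a reading: 1 percentage point)

- the earlier runs were read with a standard deviation of 1 percentage point
- a reading or a percentage of D counts all its forms, free or not
- "hardly changes" means that all values lie within two and a half points (for a concentration: within two and a half percent of the largest)

* amount of D at the end, in percent of the E charged for epsilon, theta, gamma, alpha, eta, in this order
* how that number moves from the first to the last of them (rises, then falls / hardly changes / rises all the way / falls all the way / falls, then rises)

So take each run as one average rate, D at the end over the time, which has the early lag folded in: noon gives 0.0146 /min and dusk 0.0323 /min. Dusk has 14.1 times the Q of noon but just 2.21 times the rate, so I let the rate be a ceiling times the factor Q/(Q + h). These two runs then give 0.245 M for h, the half-rate Q, the charge of Q at which the rate is half its ceiling (the usual term is half-saturation), and a ceiling of 0.0356 /min. The factor slows noon to 0.410 of the ceiling and dusk to 0.907. Over 15 min the ceiling comes to 53.4% of the charge, which the E charged can supply. Spring, which I did not use, comes out at 40.4% against a reading of 42.5%, a gap of 2.1 percentage points with a scatter of 1 point. My reckoning for epsilon, theta, gamma, alpha and eta is 24.0%, 33.2%, 40.9%, 45.9% and 49.4%, a row that rises all the way.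

The forecast, which says “That is saturation in Q, not first order.”, stands a little above mine at 24.5%, 35%, 43%, 47% and 50%, and its shape is rises all the way. The flasks give 25.1%, 34.4%, 41.7%, 46.0% and 48.8%, and the shape is rises all the way.

    E + X ⇌ X + J (K = 0.873, k = 16.8 /M/min)
    X + J ⇌ Z (K = 5.70 /M, k = 15.8 /M/min)
    Q + Z → X + D (k = 9.96 /M/min)
    L ⇌ D, rate k4*(cs4 - [D]) while solid is left; crystals form when [D] > cs4 (solubility = 19.0 mM, k = 14.9 /min)

Hold each Q against h. Epsilon has 0.817 of it, and there the falling back of Z to X + J, acting together with the short time given, is part of what keeps D at 25.1%: with that falling back removed epsilon ends at 42.9%, and ten times the time gives 94.9%. Eta has 12.2 times h, and the same removal, which accounts for a part of what is missing there, moves its D from 48.8% by 2.5 points.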